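**Retrosynthetic overview**

1. The target is epicatechin-(4β→6)-epiafzelechin-(4β→8)-epicatechin-(4β→6)-epicatechin; its flavan units are called units 1–4 from the top (unit 2 = epiafzelechin). Last disconnections: global hydrogenolysis (16 benzyl ethers, 3 blocking bromines), then the unit 2 C4–unit 3 C8 bond between an upper dimer (units 1–2) and a lower dimer (units 3–4).
2. Upper dimer: (−)-epicatechin and (−)-epiafzelechin keep their rings (chiral pool). C8 bromine caps force the 4β→6 union, and an oxygen/sulfur pair of C4 leaving groups is activated orthogonally.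
3. Lower dimer: ring C of unit 3 (O1, C2, C3, C4, C4a, C8a) is built de novo and last. The enabling feature is C4 of unit 3, a doubly benzylic methine between C4a of ring A of unit 3 and C6 of ring A of unit 4 (two phloroglucinol-type rings). It is the retron of one aldehyde carbon that undergoes two Friedel–Crafts events; before closure, ring A of unit 3 is a symmetric 3,5-dioxygenated phenoxy group, so either ortho carbon closes the same ring.
4. The acyclic aldehyde carries the O1–C2 bond and the 2,3-cis (threo) stereocentres. They come from Jacobsen–Katsuki epoxidation of a Z-cinnamate and SN2 opening of the cis-epoxide by 3,5-bis(benzyloxy)phenol.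
5. Ring order: all rings of units 1, 2 and 4 and rings A and B of unit 3 are bought; a transient oxirane is made and opened (steps 10–11); ring C of unit 3 closes in step 14; no ring is formed afterwards.

Key step: step 14

Assumption: (−)-epiafzelechin (2R,3R) is taken as a purchasable natural product, as are 3,5-bis(benzyloxy)phenol and 3,4-bis(benzyloxy)benzaldehyde. Flavan numbering (O1, C2, C3, C4, C4a, C5–C8, C8a; primed positions on ring B) is used throughout.

**Route**

Step 1
Reactants: 1 (−)-epicatechin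
Product: 2 5,7,3',4'-tetra-O-benzyl-(−)-epicatechin
Conditions: BnBr (4.4 equiv), K2CO3, DMF, 0 °C → rt
Reagents that add atoms: benzyl bromide, BrCc1ccccc1
Why: Williamson etherification of the four phenols with a carbonate base should leave the less acidic secondary 3-OH and both stereocentres untouched.

Step 2
Reactants: 2 5,7,3',4'-tetra-O-benzyl-(−)-epicatechin
Product: 3 8-bromo-5,7,3',4'-tetra-O-benzyl-(−)-epicatechin
Conditions: NBS (1.0 equiv), CH2Cl2, −78 → 0 °C
Reagents that add atoms: N-bromosuccinimide, O=C1CCC(=O)N1Br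
Why: Electrophilic aromatic bromination should occur at C8, the most nucleophilic ring A carbon of benzylated flavan-3-ols (flanked by O1 and 7-OBn), which leaves C6 as the only free ring A position.

Step 3
Reactants: 3 8-bromo-5,7,3',4'-tetra-O-benzyl-(−)-epicatechin
Product: 4 8-bromo-5,7,3',4'-tetra-O-benzyl-4β-(2-ethoxyethoxy)-(−)-epicatechin
Conditions: DDQ (2 equiv), 2-ethoxyethanol (10 equiv), CH2Cl2, rt
Reagents that add atoms: 2-ethoxyethanol, CCOCCO
Why: DDQ benzylic oxidation (hydride abstraction at C4 gives the ring A-stabilised cation) followed by capture by the alcohol on the β face, away from the α-oriented 2-aryl and 3-OH groups, should give the 4β (3,4-trans) ether.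

Step 4
Reactants: 5 (−)-epiafzelechin
Product: 6 5,7,4'-tri-O-benzyl-(−)-epiafzelechin
Conditions: BnBr (3.3 equiv), K2CO3, DMF, 0 °C → rt
Reagents that add atoms: benzyl bromide, BrCc1ccccc1
Why: Williamson etherification of the three phenols as in step 1, with no stereocentre involved.

Step 5
Reactants: 6 5,7,4'-tri-O-benzyl-(−)-epiafzelechin
Product: 7 8-bromo-5,7,4'-tri-O-benzyl-(−)-epiafzelechin
Conditions: NBS (1.0 equiv), CH2Cl2, −78 → 0 °C
Reagents that add atoms: N-bromosuccinimide, O=C1CCC(=O)N1Br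
Why: Regioselective electrophilic bromination at C8 as in step 2 installs the cap that later directs the interflavan bond to C6.

Step 6
Reactants: 7 8-bromo-5,7,4'-tri-O-benzyl-(−)-epiafzelechin
Product: 8 8-bromo-5,7,4'-tri-O-benzyl-4β-(2-ethoxyethoxy)-(−)-epiafzelechin
Conditions: DDQ (2 equiv), 2-ethoxyethanol (10 equiv), CH2Cl2, rt
Reagents that add atoms: 2-ethoxyethanol, CCOCCO
Why: DDQ benzylic C4 oxidation with alcohol capture trans to the 3-OH, as in step 3.

Step 7
Reactants: 8 8-bromo-5,7,4'-tri-O-benzyl-4β-(2-ethoxyethoxy)-(−)-epiafzelechin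
Product: 9 8-bromo-4β-(benzylthio)-5,7,4'-tri-O-benzyl-(−)-epiafzelechin
Conditions: BnSH (5 equiv), BF3·OEt2 (0.3 equiv), CH2Cl2, −40 → 0 °C
Reagents that add atoms: benzyl mercaptan, SCc1ccccc1
Why: Lewis acid ionisation of the C4 ether and capture of the cation by the thiol on the β face (thiolysis-type exchange) should give the 4β thioether, a C4 leaving group that is inert to hard Lewis acids.

Step 8
Reactants: 4 8-bromo-5,7,3',4'-tetra-O-benzyl-4β-(2-ethoxyethoxy)-(−)-epicatechin; 9 8-bromo-4β-(benzylthio)-5,7,4'-tri-O-benzyl-(−)-epiafzelechin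
Product: 10 upper dimer [8-bromo-5,7,3',4'-tetra-O-benzylepicatechin]-(4β→6)-[8-bromo-4β-(benzylthio)-5,7,4'-tri-O-benzylepiafzelechin]
Conditions: 9 (3 equiv), BF3·OEt2 (0.3 equiv), CH2Cl2, −78 → −20 °C; Et3N
Reagents that add atoms: none
Why: Friedel–Crafts-type interflavan coupling in which the hard Lewis acid ionises only the oxygen leaving group of 4, the C8 bromine leaves C6 of 9 as the only nucleophilic ring A carbon, and attack on the β face of the cation (2-aryl and 3-OH are α) sets the new C4 stereocentre as 4β.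

Step 9
Reactants: 11 3,4-bis(benzyloxy)benzaldehyde
Product: 12 methyl (Z)-3-[3,4-bis(benzyloxy)phenyl]prop-2-enoate
Conditions: (CF3CH2O)2P(O)CH2CO2Me, KN(SiMe3)2, 18-crown-6, THF, −78 °C
Reagents that add atoms: methyl bis(2,2,2-trifluoroethyl)phosphonoacetate, COC(=O)CP(=O)(OCC(F)(F)F)OCC(F)(F)F
Why: Still–Gennari variant of the Horner–Wadsworth–Emmons olefination, in which fast irreversible elimination from the kinetically formed adduct should give the Z-enoate.

Step 10
Reactants: 12 methyl (Z)-3-[3,4-bis(benzyloxy)phenyl]prop-2-enoate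
Product: 13 methyl (2S,3S)-3-[3,4-bis(benzyloxy)phenyl]oxirane-2-carboxylate (cis)
Conditions: (S,S)-MnCl(salen) (5 mol %; salen = N,N'-bis(3,5-di-tert-butylsalicylidene)cyclohexane-1,2-diaminate), 4-phenylpyridine N-oxide (0.25 equiv), aq. NaOCl (pH 11.3), CH2Cl2, 0 °C
Reagents that add atoms: sodium hypochlorite, [Na+].[O-]Cl
Why: Jacobsen–Katsuki epoxidation, for which cis-cinnamate esters are a privileged substrate class; the (S,S)-catalyst should deliver oxygen to the face that gives the (2S,3S) cis-epoxide, which fixes the absolute configuration of the future C3 and, after inversion, C2 of unit 3.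

Step 11
Reactants: 13 methyl (2S,3S)-3-[3,4-bis(benzyloxy)phenyl]oxirane-2-carboxylate; 14 3,5-bis(benzyloxy)phenol
Product: 15 methyl (2S,3R)-3-[3,4-bis(benzyloxy)phenyl]-3-[3,5-bis(benzyloxy)phenoxy]-2-hydroxypropanoate (threo)
Conditions: 14 (1.5 equiv), Cs2CO3 (0.3 equiv), DMF, 50 °C
Reagents that add atoms: none
Why: SN2 opening of the glycidic ester by the phenoxide at the benzylic carbon remote from the ester, with inversion, should convert the cis-epoxide into the threo aryl ether, that is the O1–C2 bond and the 2,3-cis relationship of unit 3.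

Step 12
Reactants: 15 methyl (2S,3R)-3-[3,4-bis(benzyloxy)phenyl]-3-[3,5-bis(benzyloxy)phenoxy]-2-hydroxypropanoate
Product: 16 methyl (2S,3R)-2-(benzyloxy)-3-[3,4-bis(benzyloxy)phenyl]-3-[3,5-bis(benzyloxy)phenoxy]propanoate
Conditions: BnBr (3 equiv), Ag2O (2 equiv), CH2Cl2, rt, dark
Reagents that add atoms: benzyl bromide, BrCc1ccccc1
Why: Silver oxide-mediated Williamson benzylation of the α-hydroxy ester proceeds without a strong base, so neither epimerisation at C2 nor β-elimination of the aryloxide should occur.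

Step 13
Reactants: 16 methyl (2S,3R)-2-(benzyloxy)-3-[3,4-bis(benzyloxy)phenyl]-3-[3,5-bis(benzyloxy)phenoxy]propanoate
Product: 17 (2S,3R)-2-(benzyloxy)-3-[3,4-bis(benzyloxy)phenyl]-3-[3,5-bis(benzyloxy)phenoxy]propanal
Conditions: i-Bu2AlH (1.1 equiv), CH2Cl2, −78 °C; aq. potassium sodium tartrate; used crude
Reagents that add atoms: none
Why: Partial reduction of an α-alkoxy ester, whose chelated tetrahedral aluminate is stable at −78 °C and should release the aldehyde only on work-up, without touching the stereocentres.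

Step 14
Reactants: 17 (2S,3R)-2-(benzyloxy)-3-[3,4-bis(benzyloxy)phenyl]-3-[3,5-bis(benzyloxy)phenoxy]propanal; 3 8-bromo-5,7,3',4'-tetra-O-benzyl-(−)-epicatechin
Product: 19 lower dimer [3,5,7,3',4'-penta-O-benzylepicatechin]-(4β→6)-[8-bromo-5,7,3',4'-tetra-O-benzylepicatechin], via flavan-3,4-diol 3-benzyl ether 18 (not isolated)
Conditions: 3 (3 equiv), TMSOTf (0.3 equiv), 4 Å MS, CH2Cl2, −78 → −40 °C; Et3N
Reagents that add atoms: none
Why: Proposed new method: the acid (TMSOTf and the TfOH it releases) activates the aldehyde of 17, and the 3,5-bis(benzyloxy)phenoxy ring attacks it through one of its two equivalent ortho carbons (6-exo-trig Friedel–Crafts hydroxyalkylation, the C=O bond lying outside the new ring) to give 18, whose C4–O bond then ionises to the benzylic cation stabilised by O1, 5-OBn and 7-OBn, which is captured by C6 of 3. The closest known reaction types are the acid cyclisation of 3-aryloxypropanals to chroman-4-ols, the double Friedel–Crafts arylation of aldehydes to diaryl- and triarylmethanes, and the Lewis acid coupling of flavan-3,4-diols or 4-alkoxyflavans with phloroglucinol-type nucleophiles; what is new is running them as one cascade on an acyclic precursor. C2 and C3 are carried in unchanged from 17, and the only new stereocentre, C4, is set in the second event, where the nucleophile adds to the half-chair cation on the β face because both the 2-aryl and the 3-OBn groups shield the α face (the uniform 3,4-trans outcome of 2,3-cis flavan-4-yl cations). Ring closure needs no regiocontrol, because both ortho carbons of the phenoxy ring give the same chroman and the para carbon cannot reach, while ring B (one activating oxygen para to its free carbon, five-membered closure) cannot compete with the triply activated ring A. On the nucleophile the C8 bromine leaves C6 as the only free ring A carbon, and its excess, together with its lower reactivity than the tethered arene, should keep ring closure ahead of intermolecular attack on the aldehyde and suppress attack of the cation by C6 or C8 of product 19.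

Step 15
Reactants: 10 upper dimer (C4 thioether); 19 lower dimer
Product: 20 protected tetramer [8-bromo-5,7,3',4'-tetra-O-benzylepicatechin]-(4β→6)-[8-bromo-5,7,4'-tri-O-benzylepiafzelechin]-(4β→8)-[3,5,7,3',4'-penta-O-benzylepicatechin]-(4β→6)-[8-bromo-5,7,3',4'-tetra-O-benzylepicatechin]
Conditions: 19 (1.5 equiv), AgBF4 (2 equiv), 4 Å MS, CH2Cl2/THF, −20 → 0 °C, dark; Et3N
Reagents that add atoms: none
Why: Thiophilic activation (the silver salt abstracts benzylthiolate from C4 of unit 2) gives the flavan-4-yl cation, which should be captured on its β face by C8 of ring A of unit 3, the innately more nucleophilic and less hindered position than C6, to form the 4β→8 bond in a Friedel–Crafts-type interflavan coupling.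

Step 16
Reactants: 20 protected tetramer
Product: 21 epicatechin-(4β→6)-epiafzelechin-(4β→8)-epicatechin-(4β→6)-epicatechin (CNP0103636.1)
Conditions: H2 (1 atm), Pd(OH)2/C, Et3N (4 equiv), THF/MeOH/H2O, rt
Reagents that add atoms: none
Why: Catalytic hydrogenolysis should cleave all sixteen benzyl ethers and hydrodebrominate the three aryl bromides (Et3N takes up HBr and keeps the acid-labile interflavan bonds intact) without touching any stereocentre.

**Compound list**

1 | (−)-epicatechin, (2R,3R) | Oc1cc(O)c2c(c1)O[C@H](c1ccc(O)c(O)c1)[C@H](O)C2 | starting material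
2 | 5,7,3',4'-tetra-O-benzyl-(−)-epicatechin | c1(OCc3ccccc3)cc(OCc3ccccc3)c2c(c1)O[C@H](c1ccc(OCc3ccccc3)c(OCc3ccccc3)c1)[C@H](O)C2 | intermediate
3 | 8-bromo-5,7,3',4'-tetra-O-benzyl-(−)-epicatechin | c1(OCc3ccccc3)cc(OCc3ccccc3)c2c(c1Br)O[C@H](c1ccc(OCc3ccccc3)c(OCc3ccccc3)c1)[C@H](O)C2 | intermediate
4 | 8-bromo-5,7,3',4'-tetra-O-benzyl-4β-(2-ethoxyethoxy)-(−)-epicatechin (2,3-cis, 3,4-trans) | c1(OCc3ccccc3)cc(OCc3ccccc3)c2c(c1Br)O[C@H](c1ccc(OCc3ccccc3)c(OCc3ccccc3)c1)[C@H](O)[C@H]2OCCOCC | intermediate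
5 | (−)-epiafzelechin, (2R,3R) | Oc1ccc([C@H]2Oc3cc(O)cc(O)c3C[C@H]2O)cc1 | starting material
6 | 5,7,4'-tri-O-benzyl-(−)-epiafzelechin | c1(OCc4ccccc4)ccc([C@H]2Oc3cc(OCc4ccccc4)cc(OCc4ccccc4)c3C[C@H]2O)cc1 | intermediate
7 | 8-bromo-5,7,4'-tri-O-benzyl-(−)-epiafzelechin | c1(OCc4ccccc4)ccc([C@H]2Oc3c(Br)c(OCc4ccccc4)cc(OCc4ccccc4)c3C[C@H]2O)cc1 | intermediate
8 | 8-bromo-5,7,4'-tri-O-benzyl-4β-(2-ethoxyethoxy)-(−)-epiafzelechin | c1(OCc4ccccc4)ccc([C@H]2Oc3c(Br)c(OCc4ccccc4)cc(OCc4ccccc4)c3[C@H](OCCOCC)[C@H]2O)cc1 | intermediate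
9 | 8-bromo-4β-(benzylthio)-5,7,4'-tri-O-benzyl-(−)-epiafzelechin | c1(OCc4ccccc4)ccc([C@H]2Oc3c(Br)c(OCc4ccccc4)cc(OCc4ccccc4)c3[C@H](SCc4ccccc4)[C@H]2O)cc1 | intermediate
10 | upper dimer, [8-bromo-5,7,3',4'-tetra-O-benzylepicatechin]-(4β→6)-[8-bromo-4β-(benzylthio)-5,7,4'-tri-O-benzylepiafzelechin] | c1(OCc6ccccc6)ccc([C@H]2Oc3c(Br)c(OCc6ccccc6)c([C@H]4c5c(OCc6ccccc6)cc(OCc6ccccc6)c(Br)c5O[C@H](c5ccc(OCc6ccccc6)c(OCc6ccccc6)c5)[C@@H]4O)c(OCc6ccccc6)c3[C@H](SCc6ccccc6)[C@H]2O)cc1 | intermediate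
11 | 3,4-bis(benzyloxy)benzaldehyde | O=Cc1ccc(OCc2ccccc2)c(OCc2ccccc2)c1 | starting material
12 | methyl (Z)-3-[3,4-bis(benzyloxy)phenyl]prop-2-enoate | COC(=O)/C=C\c1ccc(OCc2ccccc2)c(OCc2ccccc2)c1 | intermediate
13 | methyl (2S,3S)-3-[3,4-bis(benzyloxy)phenyl]oxirane-2-carboxylate (cis) | O1[C@@H](c2ccc(OCc3ccccc3)c(OCc3ccccc3)c2)[C@H]1C(=O)OC | intermediate
14 | 3,5-bis(benzyloxy)phenol | Oc1cc(OCc2ccccc2)cc(OCc2ccccc2)c1 | starting material
15 | methyl (2S,3R)-3-[3,4-bis(benzyloxy)phenyl]-3-[3,5-bis(benzyloxy)phenoxy]-2-hydroxypropanoate (threo) | c1c(OCc2ccccc2)cc(OCc2ccccc2)cc1O[C@H](c1ccc(OCc2ccccc2)c(OCc2ccccc2)c1)[C@H](O)C(=O)OC | intermediate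
16 | methyl (2S,3R)-2-(benzyloxy)-3-[3,4-bis(benzyloxy)phenyl]-3-[3,5-bis(benzyloxy)phenoxy]propanoate | c1c(OCc2ccccc2)cc(OCc2ccccc2)cc1O[C@H](c1ccc(OCc2ccccc2)c(OCc2ccccc2)c1)[C@H](OCc1ccccc1)C(=O)OC | intermediate
17 | (2S,3R)-2-(benzyloxy)-3-[3,4-bis(benzyloxy)phenyl]-3-[3,5-bis(benzyloxy)phenoxy]propanal | c1c(OCc2ccccc2)cc(OCc2ccccc2)cc1O[C@H](c1ccc(OCc2ccccc2)c(OCc2ccccc2)c1)[C@H](OCc1ccccc1)C=O | intermediate
18 | 3,5,7,3',4'-pentakis-O-benzyl-2,3-cis-flavan-3,4-diol, free 4-OH (2R; both C4 epimers, partly as the O-silyl ether) | c1c(OCc3ccccc3)cc(OCc3ccccc3)c2c1O[C@H](c1ccc(OCc3ccccc3)c(OCc3ccccc3)c1)[C@H](OCc1ccccc1)C2O | intermediate (not isolated)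
19 | lower dimer, [3,5,7,3',4'-penta-O-benzylepicatechin]-(4β→6)-[8-bromo-5,7,3',4'-tetra-O-benzylepicatechin] | c1c(OCc3ccccc3)cc(OCc3ccccc3)c2c1O[C@H](c1ccc(OCc3ccccc3)c(OCc3ccccc3)c1)[C@H](OCc1ccccc1)[C@H]2c1c(OCc3ccccc3)c(Br)c2c(c1OCc3ccccc3)C[C@@H](O)[C@@H](c1ccc(OCc3ccccc3)c(OCc3ccccc3)c1)O2 | intermediate
20 | protected tetramer (16 benzyl ethers; bromine at C8 of units 1, 2 and 4) | c1(OCc6ccccc6)ccc([C@H]2Oc3c(Br)c(OCc6ccccc6)c([C@H]4c5c(OCc6ccccc6)cc(OCc6ccccc6)c(Br)c5O[C@H](c5ccc(OCc6ccccc6)c(OCc6ccccc6)c5)[C@@H]4O)c(OCc6ccccc6)c3[C@H](c3c(OCc6ccccc6)cc(OCc6ccccc6)c4c3O[C@H](c3ccc(OCc6ccccc6)c(OCc6ccccc6)c3)[C@H](OCc6ccccc6)[C@H]4c3c(OCc6ccccc6)c(Br)c4c(c3OCc6ccccc6)C[C@@H](O)[C@@H](c3ccc(OCc6ccccc6)c(OCc6ccccc6)c3)O4)[C@H]2O)cc1 | intermediate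
21 | epicatechin-(4β→6)-epiafzelechin-(4β→8)-epicatechin-(4β→6)-epicatechin (CNP0103636.1) | Oc1ccc([C@H]2Oc3cc(O)c([C@H]4c5c(O)cc(O)cc5O[C@H](c5ccc(O)c(O)c5)[C@@H]4O)c(O)c3[C@H](c3c(O)cc(O)c4c3O[C@H](c3ccc(O)c(O)c3)[C@H](O)[C@H]4c3c(O)cc4c(c3O)C[C@@H](O)[C@@H](c3ccc(O)c(O)c3)O4)[C@H]2O)cc1 | target

**Summary**

Total step count: 16.
Longest linear sequence: 8 steps (11 → 12 → 13 → 15 → 16 → 17 → 19 → 20 → 21).

**Steps most likely to fail**

1. Step 14 (proposed new method). Intermolecular attack on the activated aldehyde may outrun ring closure and lead to open-chain adducts and oligomerisation. The α-benzyloxy aldehyde may also enolise, with epimerisation at C3 or β-elimination of the aryloxide, or the cation may be attacked on the wrong face. The fallback uses only known chemistry, sets out from 2 and comes back at 19. Compound 2 is benzylated at the 3-OH (NaH, BnBr, DMF, 0 °C) to 3,5,7,3',4'-penta-O-benzyl-(−)-epicatechin F1. F1 is oxidised with DDQ in the presence of 2-ethoxyethanol to 3,5,7,3',4'-penta-O-benzyl-4β-(2-ethoxyethoxy)-(−)-epicatechin F2. F2 is then coupled with an excess of 3 under TMSOTf at −78 °C to give 19. Ring C of unit 3 is then taken from the chiral pool instead of being built.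

2. Step 8. Attack by C6 of the capped nucleophile, which also carries a bulky C4 thioether, may be so slow that self-condensation of the electrophile through its own C6, or premature loss of the thioether, takes over. The fallback sets out from 4 and 7 and comes back at 20. Compound 4 is coupled with the thioether-free nucleophile 7 (BF3·OEt2, CH2Cl2, −78 → −20 °C) to the dimer [8-bromo-5,7,3',4'-tetra-O-benzylepicatechin]-(4β→6)-[8-bromo-5,7,4'-tri-O-benzylepiafzelechin] F3. The only C4 methylene of F3 (unit 2) is oxidised with DDQ and 2-ethoxyethanol to the 4β-(2-ethoxyethoxy) dimer F4. F4 is coupled with 19 under TMSOTf at −78 °C to give 20 directly, so that steps 6, 7 and 15 are not needed.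

3. Step 11. The ambident phenoxide may alkylate through carbon, attack may occur at the ester-bearing epoxide carbon, the electron-rich benzylic C–O bond may ionise with loss of stereospecificity, or the product may suffer base-induced elimination of the aryloxide. The fallback sets out from 13 and comes back at 15. The ester of 13 is reduced (NaBH4, MeOH/THF, 0 °C) to the cis-epoxy alcohol [(2R,3S)-3-[3,4-bis(benzyloxy)phenyl]oxiran-2-yl]methanol F5. F5 is opened at the benzylic carbon by the sodium salt of 14 (NaOH, H2O/dioxane, 70 °C), the conditions under which 3-aryl-2,3-epoxy alcohols are known to give 3-aryloxy-1,2-diols with inversion, to give (2R,3R)-3-[3,4-bis(benzyloxy)phenyl]-3-[3,5-bis(benzyloxy)phenoxy]propane-1,2-diol F6. The primary alcohol of F6 is oxidised selectively (TEMPO, PhI(OAc)2, MeCN/H2O) to (2S,3R)-3-[3,4-bis(benzyloxy)phenyl]-3-[3,5-bis(benzyloxy)phenoxy]-2-hydroxypropanoic acid F7. Esterification of F7 with TMSCHN2 in MeOH/toluene gives 15.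

Further compounds
F1 | step 14 | 3,5,7,3',4'-penta-O-benzyl-(−)-epicatechin | c1(OCc3ccccc3)cc(OCc3ccccc3)c2c(c1)O[C@H](c1ccc(OCc3ccccc3)c(OCc3ccccc3)c1)[C@H](OCc1ccccc1)C2
F2 | step 14 | 3,5,7,3',4'-penta-O-benzyl-4β-(2-ethoxyethoxy)-(−)-epicatechin | c1(OCc3ccccc3)cc(OCc3ccccc3)c2c(c1)O[C@H](c1ccc(OCc3ccccc3)c(OCc3ccccc3)c1)[C@H](OCc1ccccc1)[C@H]2OCCOCC
F3 | step 8 | [8-bromo-5,7,3',4'-tetra-O-benzylepicatechin]-(4β→6)-[8-bromo-5,7,4'-tri-O-benzylepiafzelechin] | c1(OCc6ccccc6)ccc([C@H]2Oc3c(Br)c(OCc6ccccc6)c([C@H]4c5c(OCc6ccccc6)cc(OCc6ccccc6)c(Br)c5O[C@H](c5ccc(OCc6ccccc6)c(OCc6ccccc6)c5)[C@@H]4O)c(OCc6ccccc6)c3C[C@H]2O)cc1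
F4 | step 8 | [8-bromo-5,7,3',4'-tetra-O-benzylepicatechin]-(4β→6)-[8-bromo-5,7,4'-tri-O-benzyl-4β-(2-ethoxyethoxy)epiafzelechin] | c1(OCc6ccccc6)ccc([C@H]2Oc3c(Br)c(OCc6ccccc6)c([C@H]4c5c(OCc6ccccc6)cc(OCc6ccccc6)c(Br)c5O[C@H](c5ccc(OCc6ccccc6)c(OCc6ccccc6)c5)[C@@H]4O)c(OCc6ccccc6)c3[C@H](OCCOCC)[C@H]2O)cc1
F5 | step 11 | [(2R,3S)-3-[3,4-bis(benzyloxy)phenyl]oxiran-2-yl]methanol (cis) | O1[C@@H](c2ccc(OCc3ccccc3)c(OCc3ccccc3)c2)[C@H]1CO
F6 | step 11 | (2R,3R)-3-[3,4-bis(benzyloxy)phenyl]-3-[3,5-bis(benzyloxy)phenoxy]propane-1,2-diol (threo) | c1c(OCc2ccccc2)cc(OCc2ccccc2)cc1O[C@H](c1ccc(OCc2ccccc2)c(OCc2ccccc2)c1)[C@H](O)CO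
F7 | step 11 | (2S,3R)-3-[3,4-bis(benzyloxy)phenyl]-3-[3,5-bis(benzyloxy)phenoxy]-2-hydroxypropanoic acid | c1c(OCc2ccccc2)cc(OCc2ccccc2)cc1O[C@H](c1ccc(OCc2ccccc2)c(OCc2ccccc2)c1)[C@H](O)C(=O)O
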